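**Strategy.** The six-membered ring is made as a cyclopentanone and enlarged by one carbon. The key step exploits two features of the cyclohexene: C2 is its only ring carbon without a heteroatom, and C6 is quaternary. (R)-4-Silyloxycyclopentenone supplies C4; Baylis–Hillman hydroxymethylation and an anti-selective cis-dihydroxylation relay it to C5 and C6 in one event. The ketone (future C1) can then enolise only towards C3. Simmons–Smith methylenation gives a 1-siloxybicyclo[3.1.0]hexane carrying all three oxygenated stereocentres; FeCl3 opening of this strained cyclopropane (Ito–Saegusa enlargement) inserts C2 between C1 and C3 and gives the C1-oxo C2=C3 enone. Benzoylation, hydroxyl-directed reduction and O-methylation finish the synthesis.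

Key step: step 7

Remark: atom labels C1–C6 follow the target ring at every stage (C1 OMe, C2=C3, C4 OBz, C5 OAc, C6 C(OH)CH2OBz). (R)-4-[(tert-Butyldimethylsilyl)oxy]cyclopent-2-en-1-one is assumed to be purchased enantiopure.

**Step 1**
Reactants: 1 (R)-4-[(tert-butyldimethylsilyl)oxy]cyclopent-2-en-1-one
Product: 2 (R)-4-[(tert-butyldimethylsilyl)oxy]-2-(hydroxymethyl)cyclopent-2-en-1-one
Conditions: 37% aq. HCHO, imidazole, THF/H2O (1:1), rt
Reagents that add atoms: formaldehyde, C=O
Why: Morita–Baylis–Hillman α-hydroxymethylation of a cyclic enone puts the future CH2OBz carbon on the future C6; the C4 stereocentre is not involved and no new one is formed.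

**Step 2**
Reactants: 2 (R)-4-[(tert-butyldimethylsilyl)oxy]-2-(hydroxymethyl)cyclopent-2-en-1-one
Product: 3 [(R)-3-[(tert-butyldimethylsilyl)oxy]-5-oxocyclopent-1-en-1-yl]methyl benzoate
Conditions: BzCl, pyridine, DMAP (cat.), CH2Cl2, 0 °C
Reagents that add atoms: benzoyl chloride, O=C(Cl)c1ccccc1
Why: Standard acylation of the primary allylic alcohol installs the first benzoate of the target at once, so this position needs no protecting group.

**Step 3**
Reactants: 3 [(R)-3-[(tert-butyldimethylsilyl)oxy]-5-oxocyclopent-1-en-1-yl]methyl benzoate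
Product: 4 [(1S,2S,3R)-3-[(tert-butyldimethylsilyl)oxy]-1,2-dihydroxy-5-oxocyclopentyl]methyl benzoate
Conditions: K2OsO4·2H2O (2 mol%), NMO, citric acid, t-BuOH/H2O (1:1), rt
Reagents that add atoms: osmium tetroxide (catalytic, from K2OsO4·2H2O), O=[Os](=O)(=O)=O; N-methylmorpholine N-oxide, C[N+]1([O-])CCOCC1; water, O
Why: Upjohn cis-dihydroxylation, acid-buffered for the electron-poor alkene, should add OsO4 to the enone face anti to the adjacent C4 OTBS group, so C5 and the quaternary C6 are set together with both new hydroxyls cis to each other and trans to the C4 oxygen.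

**Step 4**
Reactants: 4 [(1S,2S,3R)-3-[(tert-butyldimethylsilyl)oxy]-1,2-dihydroxy-5-oxocyclopentyl]methyl benzoate
Product: 5 [(1S,2S,3R)-2-(acetyloxy)-3-[(tert-butyldimethylsilyl)oxy]-1-hydroxy-5-oxocyclopentyl]methyl benzoate
Conditions: Ac2O (1.2 equiv), pyridine, DMAP (5 mol%), CH2Cl2, 0 °C
Reagents that add atoms: acetic anhydride, CC(=O)OC(C)=O
Why: Acylation should take the secondary C5 hydroxyl and leave the hindered tertiary C6 hydroxyl free, which installs the acetate of the target.

**Step 5**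
Reactants: 5 [(1S,2S,3R)-2-(acetyloxy)-3-[(tert-butyldimethylsilyl)oxy]-1-hydroxy-5-oxocyclopentyl]methyl benzoate
Product: 6 [(1S,4R,5S)-5-(acetyloxy)-4-[(tert-butyldimethylsilyl)oxy]-1,2-bis[(trimethylsilyl)oxy]cyclopent-2-en-1-yl]methyl benzoate
Conditions: TMSOTf (2.5 equiv), Et3N (4 equiv), CH2Cl2, −78 → 0 °C
Reagents that add atoms: trimethylsilyl triflate, C[Si](C)(C)OS(=O)(=O)C(F)(F)F
Why: Soft enolisation gives a single enol silane because C6 is quaternary and only the CH2 (future C3) flank carries α-hydrogens; the tertiary hydroxyl is silylated at the same time.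

**Step 6**
Reactants: 6 [(1S,4R,5S)-5-(acetyloxy)-4-[(tert-butyldimethylsilyl)oxy]-1,2-bis[(trimethylsilyl)oxy]cyclopent-2-en-1-yl]methyl benzoate
Product: 7 [(1S,2S,3S,4R,5R)-3-(acetyloxy)-4-[(tert-butyldimethylsilyl)oxy]-1,2-bis[(trimethylsilyl)oxy]bicyclo[3.1.0]hexan-2-yl]methyl benzoate (cyclopropane CH2 anti to the OTBS group)
Conditions: Et2Zn, CH2I2, CH2Cl2, 0 °C → rt
Reagents that add atoms: diiodomethane, ICI
Why: Furukawa-modified Simmons–Smith cyclopropanation of the electron-rich enol silane tolerates the esters; methylene should add anti to the OTBS and CH2OBz groups, but both new cyclopropane stereocentres are erased in step 7.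

**Step 7**
Reactants: 7 [(1S,2S,3S,4R,5R)-3-(acetyloxy)-4-[(tert-butyldimethylsilyl)oxy]-1,2-bis[(trimethylsilyl)oxy]bicyclo[3.1.0]hexan-2-yl]methyl benzoate
Product: 10 [(1S,5R,6S)-6-(acetyloxy)-1,5-dihydroxy-2-oxocyclohex-3-en-1-yl]methyl benzoate, via 3-chlorocyclohexanone 8 (not isolated), via bis-silyl enone 9 (not isolated)
Conditions: FeCl3 (2.2 equiv), DMF, 0 °C → rt; then Et3N, CH2Cl2, 0 °C → rt; then HF·pyridine, THF, 0 °C → rt
Reagents that add atoms: none
Why: FeCl3 converts the siloxycyclopropane into an iron(III) cyclopropoxide/alkoxy radical whose β-scission breaks the bond shared by the three- and five-membered rings (C1–C3), so release of cyclopropane strain inserts C2 and leaves a secondary C3 radical that abstracts chlorine to give the 3-chlorocyclohexanone; Et3N then eliminates HCl (E1cB) to the C2=C3 enone and HF·pyridine removes both silyl groups. The closest known reaction type is the Ito–Saegusa one-carbon ring enlargement of cycloalkanone enol silanes through 1-siloxybicyclo[n.1.0]alkanes. No ring is closed: the six-membered ring arises from the five-membered one by fission of the zero-atom bridge of the bicyclo[3.1.0]hexane. No stereocentre of the product is created, since the C3 chloride and both cyclopropane centres are erased, and C4, C5 and C6 are untouched (C6 is quaternary; C4 and C5 are not α to the carbonyl). The step needs cleavage of the internal and not an external cyclopropane bond, which formation of the secondary ring radical and relief of bicyclic strain should secure, and a single elimination direction, which is secured because C2 carries the only α-hydrogens.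

**Step 8**
Reactants: 10 [(1S,5R,6S)-6-(acetyloxy)-1,5-dihydroxy-2-oxocyclohex-3-en-1-yl]methyl benzoate
Product: 11 [(1S,5R,6S)-6-(acetyloxy)-5-(benzoyloxy)-1-hydroxy-2-oxocyclohex-3-en-1-yl]methyl benzoate
Conditions: BzCl (1.2 equiv), pyridine, DMAP (cat.), CH2Cl2, 0 °C
Reagents that add atoms: benzoyl chloride, O=C(Cl)c1ccccc1
Why: DMAP-catalysed acylation should take the secondary allylic C4 hydroxyl while the tertiary α-ketol hydroxyl at C6 is too hindered to react, and C6 has no hydrogen through which the γ-acyloxy enone could aromatise.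

**Step 9**
Reactants: 11 [(1S,5R,6S)-6-(acetyloxy)-5-(benzoyloxy)-1-hydroxy-2-oxocyclohex-3-en-1-yl]methyl benzoate
Product: 12 [(1R,2S,5R,6S)-6-(acetyloxy)-5-(benzoyloxy)-1,2-dihydroxycyclohex-3-en-1-yl]methyl benzoate
Conditions: Me4NBH(OAc)3, MeCN/AcOH (1:1), −30 °C
Reagents that add atoms: none
Why: In this Evans–Saksena-type hydroxyl-directed 1,2-reduction the C6 hydroxyl binds boron and delivers hydride to the C1 carbonyl from its own face, so the new C1 hydroxyl should be trans to the C6 hydroxyl (1S in target numbering); the esters are inert to the acidic reagent.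

**Step 10**
Reactants: 12 [(1R,2S,5R,6S)-6-(acetyloxy)-5-(benzoyloxy)-1,2-dihydroxycyclohex-3-en-1-yl]methyl benzoate
Product: 13 [(1R,2S,5R,6S)-6-(acetyloxy)-5-(benzoyloxy)-1-hydroxy-2-methoxycyclohex-3-en-1-yl]methyl benzoate
Conditions: MeOTf (1.5 equiv), 2,6-di-tert-butyl-4-methylpyridine (2.5 equiv), CH2Cl2, 0 °C → rt
Reagents that add atoms: methyl triflate, COS(=O)(=O)C(F)(F)F
Why: O-Alkylation with a hard methyl electrophile and a hindered, non-nucleophilic base leaves the three esters intact and should methylate the secondary allylic C1 hydroxyl in preference to the tertiary C6 hydroxyl.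

**Compound list**
1 | (R)-4-[(tert-butyldimethylsilyl)oxy]cyclopent-2-en-1-one | O=C1C=C[C@H](O[Si](C)(C)C(C)(C)C)C1 | starting material
2 | (R)-4-[(tert-butyldimethylsilyl)oxy]-2-(hydroxymethyl)cyclopent-2-en-1-one | O=C1C(CO)=C[C@H](O[Si](C)(C)C(C)(C)C)C1 | intermediate
3 | [(R)-3-[(tert-butyldimethylsilyl)oxy]-5-oxocyclopent-1-en-1-yl]methyl benzoate | O=C1C(COC(=O)c2ccccc2)=C[C@H](O[Si](C)(C)C(C)(C)C)C1 | intermediate
4 | [(1S,2S,3R)-3-[(tert-butyldimethylsilyl)oxy]-1,2-dihydroxy-5-oxocyclopentyl]methyl benzoate | O=C1C[C@@H](O[Si](C)(C)C(C)(C)C)[C@H](O)[C@@]1(O)COC(=O)c1ccccc1 | intermediate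
5 | [(1S,2S,3R)-2-(acetyloxy)-3-[(tert-butyldimethylsilyl)oxy]-1-hydroxy-5-oxocyclopentyl]methyl benzoate | O=C1C[C@@H](O[Si](C)(C)C(C)(C)C)[C@H](OC(C)=O)[C@@]1(O)COC(=O)c1ccccc1 | intermediate
6 | [(1S,4R,5S)-5-(acetyloxy)-4-[(tert-butyldimethylsilyl)oxy]-1,2-bis[(trimethylsilyl)oxy]cyclopent-2-en-1-yl]methyl benzoate | C[Si](C)(C)OC1=C[C@@H](O[Si](C)(C)C(C)(C)C)[C@H](OC(C)=O)[C@@]1(O[Si](C)(C)C)COC(=O)c1ccccc1 | intermediate
7 | [(1S,2S,3S,4R,5R)-3-(acetyloxy)-4-[(tert-butyldimethylsilyl)oxy]-1,2-bis[(trimethylsilyl)oxy]bicyclo[3.1.0]hexan-2-yl]methyl benzoate | C[Si](C)(C)O[C@@]12C[C@@H]1[C@@H](O[Si](C)(C)C(C)(C)C)[C@H](OC(C)=O)[C@@]2(O[Si](C)(C)C)COC(=O)c1ccccc1 | intermediate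
8 | [(1S,5S,6S)-6-(acetyloxy)-5-[(tert-butyldimethylsilyl)oxy]-4-chloro-2-oxo-1-[(trimethylsilyl)oxy]cyclohexyl]methyl benzoate (both epimers at the C–Cl carbon) | O=C1CC(Cl)[C@@H](O[Si](C)(C)C(C)(C)C)[C@H](OC(C)=O)[C@@]1(O[Si](C)(C)C)COC(=O)c1ccccc1 | intermediate
9 | [(1S,5R,6S)-6-(acetyloxy)-5-[(tert-butyldimethylsilyl)oxy]-2-oxo-1-[(trimethylsilyl)oxy]cyclohex-3-en-1-yl]methyl benzoate | O=C1C=C[C@@H](O[Si](C)(C)C(C)(C)C)[C@H](OC(C)=O)[C@@]1(O[Si](C)(C)C)COC(=O)c1ccccc1 | intermediate
10 | [(1S,5R,6S)-6-(acetyloxy)-1,5-dihydroxy-2-oxocyclohex-3-en-1-yl]methyl benzoate | O=C1C=C[C@@H](O)[C@H](OC(C)=O)[C@@]1(O)COC(=O)c1ccccc1 | intermediate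
11 | [(1S,5R,6S)-6-(acetyloxy)-5-(benzoyloxy)-1-hydroxy-2-oxocyclohex-3-en-1-yl]methyl benzoate | O=C1C=C[C@@H](OC(=O)c2ccccc2)[C@H](OC(C)=O)[C@@]1(O)COC(=O)c1ccccc1 | intermediate
12 | [(1R,2S,5R,6S)-6-(acetyloxy)-5-(benzoyloxy)-1,2-dihydroxycyclohex-3-en-1-yl]methyl benzoate | O[C@H]1C=C[C@@H](OC(=O)c2ccccc2)[C@H](OC(C)=O)[C@@]1(O)COC(=O)c1ccccc1 | intermediate
13 | [(1R,2S,5R,6S)-6-(acetyloxy)-5-(benzoyloxy)-1-hydroxy-2-methoxycyclohex-3-en-1-yl]methyl benzoate | CO[C@H]1C=C[C@@H](OC(=O)c2ccccc2)[C@H](OC(C)=O)[C@@]1(O)COC(=O)c1ccccc1 | target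

Total step count: 10. Longest linear sequence: 10 steps (1 → 13).

**Steps most likely to fail**

Step 7 (key step). The siloxycyclopropane may open at an external bond, or be merely protodesilylated to a 2-methylcyclopentanone, instead of enlarging the ring, and base-induced loss of an acyloxy group may accompany the HCl elimination. The fallback sets out from ketone 5 and comes back to the route at 10. Me3Al-promoted homologation with trimethylsilyldiazomethane (CH2Cl2, −78 → −20 °C) is a Tiffeneau–Demjanov-type insertion in which the CH2 flank should migrate in preference to the oxygenated quaternary carbon, giving [(1S,2S,3R)-2-(acetyloxy)-3-[(tert-butyldimethylsilyl)oxy]-1-hydroxy-6-oxo-5-(trimethylsilyl)cyclohexyl]methyl benzoate F1. Acidic work-up should protodesilylate it to the cyclohexanone [(1S,2S,3R)-2-(acetyloxy)-3-[(tert-butyldimethylsilyl)oxy]-1-hydroxy-6-oxocyclohexyl]methyl benzoate F2. Dehydrogenation with IBX (DMSO/toluene, 70 °C), possible only on the single CH2 flank, should give the enone [(1S,5R,6S)-6-(acetyloxy)-5-[(tert-butyldimethylsilyl)oxy]-1-hydroxy-2-oxocyclohex-3-en-1-yl]methyl benzoate F3, and HF·pyridine then removes the TBS group to give 10.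

Step 1. The zwitterionic enolate of the Baylis–Hillman reaction may expel silanolate or erode the C4 configuration, or conversion may stall. The fallback sets out from 1 and comes back at 2. α-Iodination (I2, pyridine, CH2Cl2, 0 °C) should give (R)-4-[(tert-butyldimethylsilyl)oxy]-2-iodocyclopent-2-en-1-one F4, and Stille coupling with (tributylstannyl)methanol (Pd(PPh3)4, CuI, NMP, 50 °C) installs the hydroxymethyl group to give 2.

Step 10. Because the C1 hydroxyl is flanked by the quaternary C6, methylation may be slow enough for the tertiary hydroxyl to be alkylated as well, or for an acyl group to migrate. The fallback sets out from 9, isolated when the HF·pyridine treatment of step 7 is left out, and comes back at the target 13; it keeps the tertiary oxygen silylated during methylation. Since the directing hydroxyl is then masked, a Corey–Bakshi–Shibata reduction (catalyst antipode chosen to add hydride syn to the C6 oxygen) should give [(1R,2S,5R,6S)-6-(acetyloxy)-5-[(tert-butyldimethylsilyl)oxy]-2-hydroxy-1-[(trimethylsilyl)oxy]cyclohex-3-en-1-yl]methyl benzoate F5. Methylation with MeOTf and 2,6-di-tert-butyl-4-methylpyridine, now without a competing hydroxyl, should give [(1R,2S,5R,6S)-6-(acetyloxy)-5-[(tert-butyldimethylsilyl)oxy]-2-methoxy-1-[(trimethylsilyl)oxy]cyclohex-3-en-1-yl]methyl benzoate F6. HF·pyridine removes both silyl groups to give [(1R,2S,5R,6S)-6-(acetyloxy)-1,5-dihydroxy-2-methoxycyclohex-3-en-1-yl]methyl benzoate F7, and benzoylation of its secondary C4 hydroxyl (BzCl, pyridine, DMAP, 0 °C) gives 13.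

**Further compounds**
F1 | step 7 | [(1S,2S,3R)-2-(acetyloxy)-3-[(tert-butyldimethylsilyl)oxy]-1-hydroxy-6-oxo-5-(trimethylsilyl)cyclohexyl]methyl benzoate (both epimers at the C–Si carbon) | O=C1C([Si](C)(C)C)C[C@@H](O[Si](C)(C)C(C)(C)C)[C@H](OC(C)=O)[C@@]1(O)COC(=O)c1ccccc1
F2 | step 7 | [(1S,2S,3R)-2-(acetyloxy)-3-[(tert-butyldimethylsilyl)oxy]-1-hydroxy-6-oxocyclohexyl]methyl benzoate | O=C1CC[C@@H](O[Si](C)(C)C(C)(C)C)[C@H](OC(C)=O)[C@@]1(O)COC(=O)c1ccccc1
F3 | step 7 | [(1S,5R,6S)-6-(acetyloxy)-5-[(tert-butyldimethylsilyl)oxy]-1-hydroxy-2-oxocyclohex-3-en-1-yl]methyl benzoate | O=C1C=C[C@@H](O[Si](C)(C)C(C)(C)C)[C@H](OC(C)=O)[C@@]1(O)COC(=O)c1ccccc1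
F4 | step 1 | (R)-4-[(tert-butyldimethylsilyl)oxy]-2-iodocyclopent-2-en-1-one | O=C1C(I)=C[C@H](O[Si](C)(C)C(C)(C)C)C1
F5 | step 10 | [(1R,2S,5R,6S)-6-(acetyloxy)-5-[(tert-butyldimethylsilyl)oxy]-2-hydroxy-1-[(trimethylsilyl)oxy]cyclohex-3-en-1-yl]methyl benzoate | O[C@H]1C=C[C@@H](O[Si](C)(C)C(C)(C)C)[C@H](OC(C)=O)[C@@]1(O[Si](C)(C)C)COC(=O)c1ccccc1
F6 | step 10 | [(1R,2S,5R,6S)-6-(acetyloxy)-5-[(tert-butyldimethylsilyl)oxy]-2-methoxy-1-[(trimethylsilyl)oxy]cyclohex-3-en-1-yl]methyl benzoate | CO[C@H]1C=C[C@@H](O[Si](C)(C)C(C)(C)C)[C@H](OC(C)=O)[C@@]1(O[Si](C)(C)C)COC(=O)c1ccccc1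
F7 | step 10 | [(1R,2S,5R,6S)-6-(acetyloxy)-1,5-dihydroxy-2-methoxycyclohex-3-en-1-yl]methyl benzoate | CO[C@H]1C=C[C@@H](O)[C@H](OC(C)=O)[C@@]1(O)COC(=O)c1ccccc1
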